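**Plan**

- Retrosynthesis: the two ring A MOM ethers are removed last. Ring C is then cut at C2–C3 and O1–C8a together, giving 4-methoxybenzaldehyde (its C=O becomes C2–O1) and the enol silane of a 2-fluoroaryl methyl ketone. Acetyl, prenyl and iodine are then taken off ring A in turn, back to 5-fluororesorcinol.
- Enabling feature: O1–C8a=C4a–C4=O is a vinylogous ester spanning rings A and C. C3 (alpha to C4=O) is therefore an enol carbon, and C8a (ortho to the acyl group) accepts an oxygen nucleophile once it carries fluorine.
- Fluorine marks C8a and oxygen marks C5, so the 6- versus 8-prenyl question is settled on ring A before ring C exists. The prenylated intermediate 8 is symmetric, which makes the acetylation site unambiguous.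
- Forward order: ring A is dressed (iodination, MOM, prenyl, acetyl, enol silane), ring C arises in one operation by aldol/SNAr annulation, then deprotection.
- Stereochemistry: C2 is set by a catalytic enantioselective Mukaiyama aldol addition (Si face of the aldehyde) and kept because the C2–O1 bond is not broken afterwards.

Key step: step 6

Remark: flavanone numbering is used (O1, C2, C3, C4, C4a, C5–C8, C8a; ring A benzo, ring C pyranone). The step 6 catalyst is made beforehand from N-tosyl-(R)-tryptophan and BuB(OH)2. It is assumed to open the Si face of the aldehyde; if the sense is reversed on this substrate, its enantiomer is used.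

**Step 1**
Reactants: 1 5-fluorobenzene-1,3-diol (5-fluororesorcinol); 2 iodine
Product: 3 5-fluoro-2-iodobenzene-1,3-diol
Conditions: I2, NaHCO3, H2O, 0 °C to rt
Reagents that add atoms: iodine (2), II
Why: Electrophilic aromatic iodination in aqueous bicarbonate should go to C2, the carbon ortho to both oxygens and para to fluorine, as it does for resorcinol itself under these conditions.

**Step 2**
Reactants: 3 5-fluoro-2-iodobenzene-1,3-diol; 4 chloromethyl methyl ether
Product: 5 5-fluoro-2-iodo-1,3-bis(methoxymethoxy)benzene
Conditions: MOMCl, K2CO3, acetone, 0 °C to rt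
Reagents that add atoms: chloromethyl methyl ether (4), COCCl
Why: O-Alkylation of both phenoxides (MOM ether formation) gives acetals that survive organolithium reagents and later direct the ortho-metalation.

**Step 3**
Reactants: 5 5-fluoro-2-iodo-1,3-bis(methoxymethoxy)benzene; 6 1-bromo-3-methylbut-2-ene (prenyl bromide)
Product: 8 5-fluoro-1,3-bis(methoxymethoxy)-2-(3-methylbut-2-en-1-yl)benzene, via aryllithium 7 (not isolated)
Conditions: n-BuLi, THF, −78 °C; then CuBr·SMe2 (20 mol %), prenyl bromide, −78 to 0 °C
Reagents that add atoms: 1-bromo-3-methylbut-2-ene (6), CC(C)=CCBr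
Why: Iodine–lithium exchange generates aryllithium 7 exactly at the halogenated carbon, and copper-catalysed allylic substitution (SN2) at the primary carbon of prenyl bromide should give the linear prenyl arene, because the SN2' alternative would place a quaternary carbon between two ortho substituents.

**Step 4**
Reactants: 8 5-fluoro-1,3-bis(methoxymethoxy)-2-(3-methylbut-2-en-1-yl)benzene; 9 N-methoxy-N-methylacetamide
Product: 12 1-[6-fluoro-2,4-bis(methoxymethoxy)-3-(3-methylbut-2-en-1-yl)phenyl]ethan-1-one, via aryllithium 10 (not isolated), via lithium hemiaminal adduct 11 (not isolated)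
Conditions: n-BuLi, THF, −78 °C; MeC(O)N(OMe)Me, −78 to −50 °C; AcOH quench
Reagents that add atoms: N-methoxy-N-methylacetamide (9), CC(=O)N(C)OC
Why: Directed ortho-metalation takes place at the only kind of ring C–H left (the two are equivalent by symmetry and each is flanked by F and OMOM), and Weinreb amide acylation stops at the chelated adduct 11, which gives the methyl ketone only on quench; holding 10 at −78 °C keeps it from losing LiF to an aryne.

**Step 5**
Reactants: 12 1-[6-fluoro-2,4-bis(methoxymethoxy)-3-(3-methylbut-2-en-1-yl)phenyl]ethan-1-one; 13 chlorotrimethylsilane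
Product: 15 {1-[6-fluoro-2,4-bis(methoxymethoxy)-3-(3-methylbut-2-en-1-yl)phenyl]ethenyl}oxy(trimethyl)silane, via lithium enolate 14 (not isolated)
Conditions: LiN(SiMe3)2, THF, −78 °C; Me3SiCl, −78 to 0 °C; non-aqueous work-up (pentane, filtration), used directly
Reagents that add atoms: chlorotrimethylsilane (13), C[Si](C)(C)Cl
Why: Kinetic deprotonation of the methyl ketone at its only enolisable position and O-silylation of lithium enolate 14 give the enol silane (silyl enol ether formation).

**Step 6**
Reactants: 15 {1-[6-fluoro-2,4-bis(methoxymethoxy)-3-(3-methylbut-2-en-1-yl)phenyl]ethenyl}oxy(trimethyl)silane; 16 4-methoxybenzaldehyde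
Product: 18 (2S)-2-(4-methoxyphenyl)-5,7-bis(methoxymethoxy)-6-(3-methylbut-2-en-1-yl)-2,3-dihydro-4H-chromen-4-one, via aldol trimethylsilyl ether 17 (not isolated)
Conditions: (R)-2-butyl-4-(1H-indol-3-ylmethyl)-3-tosyl-1,3,2-oxazaborolidin-5-one (20 mol %), EtCN, −78 °C; then Bu4N[Ph3SiF2] (0.4 equiv), DMF, −40 to 0 °C; AcOH/buffer quench
Reagents that add atoms: 4-methoxybenzaldehyde (16), COc1ccc(C=O)cc1
Why: Proposed new method: the chiral boron Lewis acid activates aldehyde 16 for Mukaiyama aldol attack by the CH2 terminus of enol silane 15 (C3–C2 bond) with silyl transfer to give 17, and fluoride then unmasks the C2 alkoxide, whose oxygen adds to the fluorine-bearing carbon C8a ortho to the ketone and expels fluoride (O1–C8a bond), the released fluoride desilylating the next molecule of 17 so that Me3SiF is the only by-product. The closest known reaction types are the oxazaborolidinone-catalysed Mukaiyama aldol/dihydropyranone annulation of 1-alkoxy-3-silyloxydienes with aldehydes and the intramolecular SNAr closure of alkoxides and enolates onto 2-fluoroaryl ketones to chromanones and chromones; their fusion into one fluoride-relay operation on an aryl enol silane has not been shown. Ring C closes by a six-membered addition–elimination at C8a, formally a 6-endo-trig oxa-Michael addition across C8a=C4a, with the charge of the Meisenheimer intermediate taken up by the C4 carbonyl and none of it placed on the oxygen-bearing carbons C5 and C7. C2 is set in the aldol stage by catalyst control (the indole ring shields one face of the boron-bound aldehyde and leaves the Si face open) and is carried through with retention because the C2–O1 bond is never broken. The step needs enantiofacial selectivity (catalyst), a single direction of ring closure (only C8a carries a leaving group, which fixes prenyl at C6) and cyclisation faster than retro-aldol or base-induced ring opening (low temperature, substoichiometric fluoride, buffered quench).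

**Step 7**
Reactants: 18 (2S)-2-(4-methoxyphenyl)-5,7-bis(methoxymethoxy)-6-(3-methylbut-2-en-1-yl)-2,3-dihydro-4H-chromen-4-one
Product: 19 (2S)-5,7-dihydroxy-2-(4-methoxyphenyl)-6-(3-methylbut-2-en-1-yl)-2,3-dihydro-4H-chromen-4-one
Conditions: HCl (about 1 M) in MeOH, 25–40 °C, stopped at full conversion
Reagents that add atoms: none
Why: Acid-catalysed acetal exchange with methanol should remove both MOM groups (the C5 one assisted by the C4 carbonyl) while the aryl methyl ether is inert and C2 is untouched, flavanones being configurationally stable to dilute acid.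

**Compound list**

1 | 5-fluorobenzene-1,3-diol | Oc1cc(F)cc(O)c1 | starting material
2 | iodine | II | starting material
3 | 5-fluoro-2-iodobenzene-1,3-diol | Oc1cc(F)cc(O)c1I | intermediate
4 | chloromethyl methyl ether | COCCl | starting material
5 | 5-fluoro-2-iodo-1,3-bis(methoxymethoxy)benzene | COCOc1cc(F)cc(OCOC)c1I | intermediate
6 | 1-bromo-3-methylbut-2-ene | CC(C)=CCBr | starting material
7 | [4-fluoro-2,6-bis(methoxymethoxy)phenyl]lithium | [Li]c1c(OCOC)cc(F)cc1OCOC | intermediate
8 | 5-fluoro-1,3-bis(methoxymethoxy)-2-(3-methylbut-2-en-1-yl)benzene | COCOc1cc(F)cc(OCOC)c1CC=C(C)C | intermediate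
9 | N-methoxy-N-methylacetamide | CC(=O)N(C)OC | starting material
10 | [6-fluoro-2,4-bis(methoxymethoxy)-3-(3-methylbut-2-en-1-yl)phenyl]lithium | [Li]c1c(F)cc(OCOC)c(CC=C(C)C)c1OCOC | intermediate
11 | lithium 1-[6-fluoro-2,4-bis(methoxymethoxy)-3-(3-methylbut-2-en-1-yl)phenyl]-1-[methoxy(methyl)amino]ethan-1-olate | CC(O[Li])(N(C)OC)c1c(F)cc(OCOC)c(CC=C(C)C)c1OCOC | intermediate
12 | 1-[6-fluoro-2,4-bis(methoxymethoxy)-3-(3-methylbut-2-en-1-yl)phenyl]ethan-1-one | CC(=O)c1c(F)cc(OCOC)c(CC=C(C)C)c1OCOC | intermediate
13 | chlorotrimethylsilane | C[Si](C)(C)Cl | starting material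
14 | lithium 1-[6-fluoro-2,4-bis(methoxymethoxy)-3-(3-methylbut-2-en-1-yl)phenyl]ethen-1-olate | C=C(O[Li])c1c(F)cc(OCOC)c(CC=C(C)C)c1OCOC | intermediate
15 | {1-[6-fluoro-2,4-bis(methoxymethoxy)-3-(3-methylbut-2-en-1-yl)phenyl]ethenyl}oxy(trimethyl)silane | C=C(O[Si](C)(C)C)c1c(F)cc(OCOC)c(CC=C(C)C)c1OCOC | intermediate
16 | 4-methoxybenzaldehyde | COc1ccc(C=O)cc1 | starting material
17 | (3S)-1-[6-fluoro-2,4-bis(methoxymethoxy)-3-(3-methylbut-2-en-1-yl)phenyl]-3-(4-methoxyphenyl)-3-[(trimethylsilyl)oxy]propan-1-one | COc1ccc([C@@H](O[Si](C)(C)C)CC(=O)c2c(F)cc(OCOC)c(CC=C(C)C)c2OCOC)cc1 | intermediate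
18 | (2S)-2-(4-methoxyphenyl)-5,7-bis(methoxymethoxy)-6-(3-methylbut-2-en-1-yl)-2,3-dihydro-4H-chromen-4-one | COc1ccc([C@@H]2CC(=O)c3c(cc(OCOC)c(CC=C(C)C)c3OCOC)O2)cc1 | intermediate
19 | (2S)-5,7-dihydroxy-2-(4-methoxyphenyl)-6-(3-methylbut-2-en-1-yl)-2,3-dihydro-4H-chromen-4-one | COc1ccc([C@@H]2CC(=O)c3c(cc(O)c(CC=C(C)C)c3O)O2)cc1 | target

**Step count and risks**

Total step count: 7. Longest linear sequence: 7 steps (from 1).

Steps most likely to fail:

1. Step 6. The transient alkoxide may undergo retro-aldol cleavage or elimination faster than it cyclises, the fluoride medium may open the finished flavanone reversibly and erode the enantiomeric purity, or facial control with the electron-rich aldehyde may be insufficient. The fallback uses known chemistry, sets out from 12 and comes back at 18. Claisen condensation of 12 with ethyl formate (NaOEt, THF) gives (Z)-1-[6-fluoro-2,4-bis(methoxymethoxy)-3-(3-methylbut-2-en-1-yl)phenyl]-3-hydroxyprop-2-en-1-one F1. K2CO3 in DMF at 60 °C closes the pyranone ring by intramolecular SNAr of the enolate oxygen at the C–F carbon to give 5,7-bis(methoxymethoxy)-6-(3-methylbut-2-en-1-yl)-4H-chromen-4-one F2. Asymmetric 1,4-addition of 4-methoxyphenylboronic acid to F2, catalysed by [Rh(OH)(cod)]2 (monovalent rhodium) with an electron-poor atropisomeric bisphosphine of the MeO-BIPHEP type (ligand enantiomer chosen for the 2S product), then gives 18. The stereocentre is thus set last, with no alkoxide or fluoride present.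

2. Step 7. Acid may cyclise the prenyl group onto a flanking phenol, add methanol across the alkene, or open ring C reversibly with loss of configurational purity. The fallback sets out from 18 and comes back at 19, and replaces acid solvolysis by trans-silylation. Me3SiOTf and 2,2'-bipyridyl in CH2Cl2 at 0 °C should convert both aryl MOM ethers, through N-(methoxymethyl)bipyridinium intermediates and without free Brønsted acid, into (2S)-2-(4-methoxyphenyl)-6-(3-methylbut-2-en-1-yl)-5,7-bis[(trimethylsilyl)oxy]-2,3-dihydro-4H-chromen-4-one F3. Addition of water at 0–20 °C then hydrolyses the silyl ethers to 19.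

3. Step 1. Iodination may go in part to the carbon next to fluorine or run on to di-iodination. The fallback sets out from 1 and comes back at 7, with C–H lithiation in place of halogenation. Bis-MOM protection of 1 (MOMCl, K2CO3, acetone) gives 1-fluoro-3,5-bis(methoxymethoxy)benzene F4. Coordination-controlled ortho-lithiation (n-BuLi, Et2O/hexane, 0 °C, no amine additive) between the two MOM ethers then gives aryllithium 7 directly, which is prenylated as in step 3. The regioselectivity of this lithiation is itself uncertain because fluorine also acidifies its neighbours, but any fluorine-flanked aryllithium would lose LiF at this temperature and so should not be carried forward as a regioisomer.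

**Further compounds**

F1 | step 6 | (Z)-1-[6-fluoro-2,4-bis(methoxymethoxy)-3-(3-methylbut-2-en-1-yl)phenyl]-3-hydroxyprop-2-en-1-one | O/C=C\C(=O)c1c(F)cc(OCOC)c(CC=C(C)C)c1OCOC
F2 | step 6 | 5,7-bis(methoxymethoxy)-6-(3-methylbut-2-en-1-yl)-4H-chromen-4-one | O=c1ccoc2cc(OCOC)c(CC=C(C)C)c(OCOC)c12
F3 | step 7 | (2S)-2-(4-methoxyphenyl)-6-(3-methylbut-2-en-1-yl)-5,7-bis[(trimethylsilyl)oxy]-2,3-dihydro-4H-chromen-4-one | COc1ccc([C@@H]2CC(=O)c3c(cc(O[Si](C)(C)C)c(CC=C(C)C)c3O[Si](C)(C)C)O2)cc1
F4 | step 1 | 1-fluoro-3,5-bis(methoxymethoxy)benzene | COCOc1cc(F)cc(OCOC)c1
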